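## Retrosynthetic overview

1. The C3a–prenyl bond is cut first and made last. Target 12 comes from the aromatic (S)-dihydrobenzofuran 11 and prenyl bromide by a dearomatising C-prenylation anti to the C2 substituent, which sets C3a.
2. The O1–C2 bond: 11 comes from the (R)-epoxyprenyl phenolate 10 by 5-exo epoxide opening with inversion. This is the closure nature uses for hydroxyisopropyl-dihydrofurans.
3. The epoxide oxygen: 10 comes from Shi mono-epoxidation of symmetric deoxycohumulone, carried as triacetate 8, in which both prenyl groups are equivalent.
4. Deoxycohumulone 6 comes from phloroglucinol, isobutyryl chloride and two prenyl bromides.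
5. Ring order: the carbocycle is bought as phloroglucinol. The dihydrofuran is the only ring made, in the last flask, just before dearomatisation.

Assumption: the SMILES is read as (2S,3aS), with the C2 hydroxyisopropyl group and the C3a prenyl group trans on the five-membered ring. The β-tricarbonyl is drawn as one of several rapidly equilibrating enol tautomers. Benzofuran numbering (O1, C2, C3, C3a, C4–C7, C7a) is used throughout.

## Route

Step 1
Reactants: 1 phloroglucinol; 2 isobutyryl chloride
Product: 3 phlorisobutyrophenone
Conditions: AlCl3 (3.5 equiv), PhNO2/CH2Cl2, 0 → 45 °C; aq HCl work-up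
Reagents that add atoms: isobutyryl chloride CC(C)C(=O)Cl
Why: Friedel–Crafts acylation of the threefold-symmetric, strongly activated ring gives one monoketone, because the chelated acyl group deactivates the ring towards a second acylation; no stereocentre is formed.

Step 2
Reactants: 3 phlorisobutyrophenone; 4 prenyl bromide (2.1 equiv)
Product: 6 deoxycohumulone, via monoprenyl phlorisobutyrophenone 5 (not isolated)
Conditions: KOH (2.1 equiv), degassed H2O, 0 °C → rt, N2; then acidify
Reagents that add atoms: prenyl bromide CC(C)=CCBr
Why: Phenolate C-alkylation (biomimetic aromatic prenylation) works because water solvates the phenolate oxygens, so the soft allylic bromide attacks the two free ring carbons one after the other; no stereocentre is formed.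

Step 3
Reactants: 6 deoxycohumulone; 7 acetic anhydride
Product: 8 deoxycohumulone tri-O-acetate
Conditions: Ac2O (5 equiv), DMAP (5 mol %), pyridine, 0 °C → rt
Reagents that add atoms: acetic anhydride CC(=O)OC(C)=O
Why: Exhaustive O-acetylation (DMAP-catalysed esterification) turns the oxidation-prone hexasubstituted phenol into an electron-poor arene, so the dioxirane of step 4 can only react with the alkenes.

Step 4
Reactants: 8 deoxycohumulone tri-O-acetate
Product: 9 (R)-mono-epoxide of triacetate 8
Conditions: D-fructose-derived Shi ketone (30 mol %), Oxone, K2CO3, Bu4NHSO4 (4 mol %), MeCN–DMM/aq Na2B4O7–Na2EDTA, −10 → 0 °C, stopped at ca. 60 % conversion; 8 recycled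
Reagents that add atoms: Oxone, active component potassium peroxymonosulfate [K+].[O-]S(=O)(=O)OO
Why: In this Shi asymmetric epoxidation the two prenyl groups are homotopic, so attack on either gives the same mono-epoxide; the spiro transition state of the D-fructose dioxirane delivers oxygen to the alkene face that makes the CH carbon (R), and the hindered di-ortho-substituted aryl acetates survive the cold buffer as enol esters do.

Step 5
Reactants: 9 (R)-mono-epoxide of triacetate 8; 4 prenyl bromide (1.3 equiv)
Product: 12 (2S,3aS)-target CNP0361579.1, via phenolate epoxide 10 (not isolated), via dihydrobenzofuran 11 (not isolated)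
Conditions: NaOMe (3.0 equiv), degassed MeOH, 0 °C → rt, 1 h; then prenyl bromide, −20 → 0 °C, Ar; 1 M HCl quench
Reagents that add atoms: prenyl bromide CC(C)=CCBr
Why: Proposed new method: methoxide strips the three aryl acetates (Zemplén-type transesterification), the freed oxygen para to the acyl group (the most acidic and the only non-chelated one) opens the (R)-epoxide at its CH carbon in a Baldwin-favoured 5-exo-tet SN2 with inversion to give (S)-11, and the resulting dianion is C-prenylated at the ring-fusion carbon C3a in an alkylative dearomatisation of the kind that turns deoxyhumulones into hop β-acids, the bromide approaching anti to the bulky C2 hydroxyisopropyl group as in the trans-selective α-alkylation of γ-substituted butyrolactone enolates (this sets 3aS), while C3a should beat the electronically equivalent C7 because its alkyl arm is tied back in the ring and pyramidalisation relieves the strain of the fused five-membered ring.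

## Compound list

1 | phloroglucinol (benzene-1,3,5-triol) | Oc1cc(O)cc(O)c1 | starting material
2 | isobutyryl chloride | CC(C)C(=O)Cl | starting material
3 | phlorisobutyrophenone, 2-methyl-1-(2,4,6-trihydroxyphenyl)propan-1-one | CC(C)C(=O)c1c(O)cc(O)cc1O | intermediate
4 | prenyl bromide (1-bromo-3-methylbut-2-ene) | CC(C)=CCBr | starting material
5 | 3-prenylphlorisobutyrophenone (not isolated) | CC(C)C(=O)c1c(O)cc(O)c(CC=C(C)C)c1O | intermediate
6 | deoxycohumulone, 3,5-diprenylphlorisobutyrophenone | CC(C)C(=O)c1c(O)c(CC=C(C)C)c(O)c(CC=C(C)C)c1O | intermediate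
7 | acetic anhydride | CC(=O)OC(C)=O | starting material
8 | deoxycohumulone tri-O-acetate | CC(C)C(=O)c1c(OC(C)=O)c(CC=C(C)C)c(OC(C)=O)c(CC=C(C)C)c1OC(C)=O | intermediate
9 | 2-isobutyryl-4-{[(2R)-3,3-dimethyloxiran-2-yl]methyl}-6-prenylbenzene-1,3,5-triyl triacetate | CC(C)C(=O)c1c(OC(C)=O)c(CC=C(C)C)c(OC(C)=O)c(C[C@H]2OC2(C)C)c1OC(C)=O | intermediate
10 | 1-(3-{[(2R)-3,3-dimethyloxiran-2-yl]methyl}-2,4,6-trihydroxy-5-prenylphenyl)-2-methylpropan-1-one, present as sodium phenolate (not isolated) | CC(C)C(=O)c1c(O)c(CC=C(C)C)c(O)c(C[C@H]2OC2(C)C)c1O | intermediate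
11 | 1-[(2S)-4,6-dihydroxy-2-(2-hydroxypropan-2-yl)-7-prenyl-2,3-dihydro-1-benzofuran-5-yl]-2-methylpropan-1-one (not isolated) | CC(C)=CCc1c2O[C@H](C(C)(C)O)Cc2c(O)c(C(=O)C(C)C)c1O | intermediate
12 | (2S,3aS)-6-hydroxy-2-(2-hydroxypropan-2-yl)-5-isobutyryl-3a,7-diprenyl-3,3a-dihydro-1-benzofuran-4(2H)-one | CC(C)=CCC1=C2O[C@H](C(C)(C)O)C[C@]2(CC=C(C)C)C(=O)C(C(=O)C(C)C)=C1O | target

## Step count and risks

Total step count: 5. Longest linear sequence: 5 (1 → 3 → 6 → 8 → 9 → 12).

**Step 5 (most at risk).**
- C7 is electronically equivalent to C3a, so the 7,7-diprenyl regioisomer may compete.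
- The oxygen ortho to the acyl group may close the ring instead.
- The 1,3-induction may be only moderate.

The fallback sets out from 6 and comes back at 12. Compound 6 is C-prenylated once more with 4 (KOH, H2O/PhCl, phase transfer, 0 °C) at a prenyl-bearing carbon to give achiral colupulone F1. The quaternary carbon is then in place before any ring exists and without regiochemical ambiguity. Shi epoxidation with the same D-fructose ketone and sub-stoichiometric Oxone oxidises one geminal prenyl group to the (6S)-colupulone (R)-mono-epoxide F2. F2 closes 5-exo through the C5 enol oxygen in the buffer to give 12. The CH centre is catalyst-controlled there, but the quaternary centre is set only statistically. The C3a epimer and the isomers from the C4 prenyl group must therefore be removed by chromatography.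

**Step 4.**
- The mono/bis-epoxide ratio is statistical.
- Some acetate may be lost in the buffer.
- The ee on a prenyl arene is uncertain.

The fallback sets out from 8 and comes back at 11. Sharpless asymmetric dihydroxylation is run under neutral conditions (K2OsO2(OH)4, (DHQD)2PHAL, NMO, acetone/H2O, 0 °C, slow addition, partial conversion) and gives the (R)-mono-diol triacetate F3. Catalytic K2CO3 in degassed MeOH frees the (R)-diol of deoxycohumulone F4. An intramolecular Mitsunobu etherification (PPh3, DIAD, THF, 0 °C) then activates only the secondary alcohol and lets the acidic para-phenol displace it with inversion to give (S)-11. Compound 11 is isolated and prenylated as in the second half of step 5.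

**Step 2.**
- Mono-, di- and tri-prenylated products form together.
- O-alkylation competes.
- The product is air-sensitive.

The fallback sets out from 3 and comes back at 6. Phenolate SN2 chemistry is replaced by a cationic Friedel–Crafts prenylation with 2-methylbut-3-en-2-ol and BF3·OEt2 in dioxane at rt. This cannot dearomatise the ring and stops at C-substitution of the two free positions. It makes no compound outside the list (none F0).

## Further compounds

F1 | step 5 | colupulone, 3,5-dihydroxy-2-isobutyryl-4,6,6-triprenylcyclohexa-2,4-dien-1-one | CC(C)C(=O)C1=C(O)C(CC=C(C)C)=C(O)C(CC=C(C)C)(CC=C(C)C)C1=O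
F2 | step 5 | (6S)-6-{[(2R)-3,3-dimethyloxiran-2-yl]methyl}-3,5-dihydroxy-2-isobutyryl-4,6-diprenylcyclohexa-2,4-dien-1-one | CC(C)=CCC1=C(O)[C@@](C[C@H]2OC2(C)C)(CC=C(C)C)C(=O)C(C(=O)C(C)C)=C1O
F3 | step 4 | 2-[(2R)-2,3-dihydroxy-3-methylbutyl]-4-isobutyryl-6-prenylbenzene-1,3,5-triyl triacetate | CC(C)C(=O)c1c(OC(C)=O)c(CC=C(C)C)c(OC(C)=O)c(C[C@@H](O)C(C)(C)O)c1OC(C)=O
F4 | step 4 | 1-{3-[(2R)-2,3-dihydroxy-3-methylbutyl]-2,4,6-trihydroxy-5-prenylphenyl}-2-methylpropan-1-one | CC(C)C(=O)c1c(O)c(CC=C(C)C)c(O)c(C[C@@H](O)C(C)(C)O)c1O
F0 | step 2 | none | none
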